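(The numbers in the tables were generated by integration with constants of no real substance, noise included.)

The time of reading is the same for both flasks, 40 h, so two things are wanted: the fraction of J that has reacted by then, and the share of that J which has become Q.

| setting | birch | elm | Wednesday's | Sunday's |
|---|---|---|---|---|
| J | 0.018 M | 0.039 M | 0.030 M | 0.050 M |
| temperature | −30 °C | −8 °C |  |  |
| remark | run made earlier | run made earlier | at −40 °C throughout | at −40 °C until 20 h, from then on at 0 °C |
| time |  |  | 40 h | 40 h |

- birch (time / h: Q / %): 2.50: 0.1; 6.00: 2.3; 12.0: 4.4; 20.0: 9.5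
- elm (time / h: Q / %): 0.833: 8.7; 2.00: 21.1; 4.00: 36.6; 6.00: 48.3

(each reading ± 0.5 percentage points)

- which one finishes higher in amount of Q, in percent of the J charged ("neither" within 2 percentage points) (Wednesday's / Sunday's / neither)
- amount of Q at the end, in percent of the J charged, Wednesday's
- amount of Q at the end, in percent of the J charged, Sunday's

- a reading or a percentage of Q counts all its forms, free or not

Start with the main step by itself. If c_J falls first-order, dc_J/dt = −k·c_J integrates to c_J = charge × exp(−kt), and every J lost counts as Q. The last elm reading then gives k = 0.110 h⁻¹, and in this picture Q ends near 100 per cent.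

Now add one process: suppose a fixed share of the reacted J ends as Q. Q is then that share times the fraction reacted, so its gains over equal intervals shrink by a constant factor. Elm gains 21.1%, 16 percentage points and 12 points in steps of 2.00 h, which is a factor of 0.745 per step. Summing such gains without end gives the ceiling, the Q reached once J has reacted away, or in the usual term the selectivity towards Q: 82.6%. A shift of 0.5 points in the last gain moves this reading between 77.7% and 88.1%. Carrying it to another temperature and charge is an assumption.

Then comes the rest, temperature. With the ceiling, elm gives k = 0.147 h⁻¹ and birch's last reading 0.00611 h⁻¹. A straight line of ln k against temperature gives 0.00144 h⁻¹ at −40 °C and 0.469 h⁻¹ at 0 °C. My own reckoning is therefore 4.61% for Wednesday's and, after 9.38 lifetimes in the warm stretch, 82.6% for Sunday's, which is higher. Birch's first reading, 0.1%, lies below the curve's 1.25%, so the Wednesday figure is uncertain.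

The forecast says Sunday's, with 3.3% and 98%, on the ground that "conversion is essentially complete". It stands above my reckoning on Sunday's and below it on Wednesday's.

Sunday's finishes higher, 78.1% against Wednesday's 5.41%. At 40.0 h Sunday's holds X, a second product beside Q, at 21.8%, each X counting as two, beside 0.0968% of J, and after 400 h Q in Sunday's reads 78.2%. The ceiling times Sunday's conversion of 99.9% gives 82.5%, which is 4.4 points above the flask. The forecast stands 20 points above it.

    J + Q → 2 Q (k = 0.0410 M⁻¹ min⁻¹, Ea = 42.0 kJ mol⁻¹)
    J → Q (k = 6.00 × 10⁻⁶ min⁻¹, Ea = 85.0 kJ mol⁻¹)
    G ⇌ Q, rate k3*(cs3 - [Q]) while solid is left; crystals form when [Q] > cs3 (solubility = 1.10 mM, k = 0.0540 min⁻¹)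
    J + Q → X (k = 0.00720 M⁻¹ min⁻¹, Ea = 47.0 kJ mol⁻¹)
    (constants at −40 °C)

For Sunday's flask charged with 0.013 M of J, the ceiling gives 82.6%. The computed result is 86.4%, with X at 13.4% and J at 0.19%.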